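3 questions stand on this flask: how much target it holds at 30 h, which change helps, and how much target north leaves.

starting material 3.0 M; gas phase 200 mM (held); protic impurity 0.300 M; time 30 h

    starting material + dissolved gas → target (k1 = 0.23 M⁻¹ h⁻¹)
    gas phase ⇌ dissolved gas, rate k2*(csat - [dissolved gas]) (k2 = 7.3 h⁻¹, csat = 200 mM)
    starting material + protic impurity → quenched substrate (k3 = 0.027 M⁻¹ h⁻¹)
    target → over-reaction product (k4 = 0.14 h⁻¹)
    starting material → side product (k5 = 0.016 h⁻¹)

- how much target there is at 30 h, in percent of the starting material charged
- the change that raises the amount of target at 30 h, in percent of the starting material charged most ("none" if none brings more than 2 percentage points) (north / east / none)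
- amount of target at 30 h, in percent of the starting material charged, after north

- north: doubling the saturation concentration of gas phase, all else as stated
- east: doubling the transfer coefficient of step 2, all else as stated

- at the start none of the gas is dissolved
- run time (flask): 30 h

In the first instants the flask holds no dissolved gas, and transfer fills the solution within about 8.22 min. Starting material consumes dissolved gas at 0.690 h⁻¹, slower than transfer at 7.3 h⁻¹, so the reckoned level of dissolved gas at the charged starting material is near 0.183 M, and it then climbs towards 200 mM.

This reckoning takes the gas at 200 mM, which makes the loss of starting material pseudo-first-order. Target forms with the gain constant 0.0460 h⁻¹. Starting material falls with the loss constant 0.0701 h⁻¹, which also counts side product and quenching at the charged impurity.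

In the middle of the run target climbs, and this reckoning puts its peak near 9.90 h.

Late in the run target decays faster than starting material, so it trails starting material. The trailing ratio is target per starting material once the start-up has died away: the gain constant over the gap between the two loss constants, 0.658. The start-up factor at 30 h is 0.877, and reckoned starting material is 12.2 %. The product of trailing ratio, start-up factor and reckoned starting material gives the reckoned target.

| | gain constant | loss constant | trailing ratio | target at 30 h |
|---|---|---|---|---|
| flask | 0.0460 h⁻¹ | 0.0701 h⁻¹ | 0.658 | 7.05 % |
| north | 0.0920 h⁻¹ | 0.116 h⁻¹ | 3.85 | 6.05 % |

North raises the ratio but narrows the gap, and reckoned target ends lower, by 1 percentage point. East doubles a transfer already faster than the uptake of dissolved gas. This reckoning therefore chooses none.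

The forecast gives 7.7 %, none and 6.5 %, holding that north “uses up the starting material sooner, leaving more time for over-reaction”.

The simulation gives 7.70 %, best none, and 6.63 % after north, with gains of −1.1 points for north and −0.074 points for east. Target stays low because it passes on to over-reaction product: with that path taken away, the same flask holds 57.5 % instead of 7.70 %, and the choice of best change turns. In the flask at 30 h, the readings give 0.528 target per starting material, against 0.577 from ratio and start-up factor. In the neighbour flask, the same charge read at 3.0 d, the readings give 0.604 against the trailing ratio 0.658, with 0.592 % target beside 0.98 % starting material.

The constants are those of an exercise; the flask was simulated.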